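**Plan**
- Retrosynthesis: the three pyrrole C–Br bonds (C3, C4, C5) are removed first; the pyrrole is then cut at N–C2 and at C4–C5, which leaves a chromone and nitromethane.
- Enabling feature: the 2-hydroxyphenyl group on pyrrole C2, together with pyrrole C3 and C4, is a chromone in ring-opened form (chromone C4, C3, C2 become pyrrole C2, C3, C4; chromone O1 is the phenol oxygen). The ring oxygen can therefore leave as phenoxide and deliver the aromatic oxidation level without an oxidant, while pyrrole C5 and the nitrogen are one nitromethane.
- Forward order: the dibrominated benzene ring is bought; the pyranone ring is closed (enaminone, then acid), opened again in the flask in which the pyrrole ring closes, and the pyrrole is tribrominated last.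
- Stereochemistry: the target has no stereocentre and no stereogenic double bond; the one sp3 centre formed on the way is racemic and is erased in the same flask.

Key step: step 3

**Step 1**
Reactants: 1 3',5'-dibromo-2'-hydroxyacetophenone; 2 N,N-dimethylformamide dimethyl acetal
Product: 3 (E)-1-(3,5-dibromo-2-hydroxyphenyl)-3-(dimethylamino)prop-2-en-1-one
Conditions: 2 (1.5 equiv), toluene, 90 °C
Reagents that add atoms: none
Why: Condensation of an aryl methyl ketone with an amide acetal (enaminone formation) is standard for 2'-hydroxyacetophenones, the hydrogen-bonded phenol should be spared at this temperature, and the conjugated E isomer is the thermodynamic product.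

**Step 2**
Reactants: 3 (E)-1-(3,5-dibromo-2-hydroxyphenyl)-3-(dimethylamino)prop-2-en-1-one
Product: 4 6,8-dibromo-4H-chromen-4-one
Conditions: conc. HCl, CH2Cl2, 40 °C
Reagents that add atoms: none
Why: Acid-promoted intramolecular addition–elimination (oxa-Michael addition of the phenol to the protonated enaminone, then loss of the amine) is the usual closure of such enaminones to 3-unsubstituted chromones.

**Step 3**
Reactants: 4 6,8-dibromo-4H-chromen-4-one; 5 nitromethane
Product: 10 2,4-dibromo-6-(1H-pyrrol-2-yl)phenol, via nitromethylchromanone 6 (not isolated), via Z-nitroenone 7 (not isolated), via Z-aminoenone 8 (not isolated), via 2H-pyrrole 9 (not isolated)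
Conditions: 5 (3 equiv), DBU (2.2 equiv), THF, 0 °C to rt; then AcOH, Zn dust (12 equiv), 0 to 60 °C, same flask
Reagents that add atoms: none
Why: Proposed new method: the DBU nitronate of 5 should add in a Michael sense to C2 of 4 to give nitromethylchromanone 6, and the base should open 6 by retro-oxa-Michael (E1cB) loss of the dibromophenoxide to nitroenone 7, held as a delocalized phenoxide/vinylogous nitronate that pulls the addition forward and lets the double-bond geometry equilibrate. After acidification, zinc in acetic acid should reduce the nitro group to the amine (three Zn per nitro group), and in Z-aminoenone 8 the amine condenses with the former chromone carbonyl in a 5-exo-trig closure to 2H-pyrrole 9, which a proton shift turns into the aromatic 1H-pyrrole 10; this is the only ring that closes, while the pyranone ring is the one that opens and its oxygen supplies the oxidation level. The closest known reaction types are the recyclization of chromones by hydrazine or hydroxylamine to 2-hydroxyphenyl azoles, the base-mediated addition of nitroalkanes to chromones that carry an activating group, and the reductive cyclization of γ-nitro ketones to 1-pyrrolines with zinc and acetic acid. No stereocentre has to be controlled, since C2 of racemic 6 is erased on ring opening. The step needs attack at C2 and not at the carbonyl, which the soft stabilized nitronate and the two ring bromines (a more electrophilic C2 and a better phenoxide leaving group) should secure, and it needs reduction of the nitro group without loss of aryl bromine or saturation of the enone, for which zinc in acetic acid is chosen over catalytic hydrogenation. Geometric isomers and ring-closed forms of 7 and 8 that cannot cyclize should return to 8 by reversible oxa-Michael addition of the phenol, so that the irreversible aromatization drains the equilibrium.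

**Step 4**
Reactants: 10 2,4-dibromo-6-(1H-pyrrol-2-yl)phenol
Product: 11 pentabromopseudilin, 2,4-dibromo-6-(3,4,5-tribromo-1H-pyrrol-2-yl)phenol
Conditions: NBS (3.05 equiv), THF, −78 °C to 0 °C, dark
Reagents that add atoms: N-bromosuccinimide, O=C1CCC(=O)N1Br
Why: Electrophilic aromatic bromination should take the three free pyrrole positions (C5, then C3 and C4), the most nucleophilic sites of the molecule, because the phenol ring already carries a substituent at both ortho positions and at the para position.

**Compound list**
1 | 3',5'-dibromo-2'-hydroxyacetophenone, 1-(3,5-dibromo-2-hydroxyphenyl)ethan-1-one | CC(=O)c1cc(Br)cc(Br)c1O | starting material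
2 | N,N-dimethylformamide dimethyl acetal | COC(OC)N(C)C | starting material
3 | (E)-1-(3,5-dibromo-2-hydroxyphenyl)-3-(dimethylamino)prop-2-en-1-one | CN(C)/C=C/C(=O)c1cc(Br)cc(Br)c1O | intermediate
4 | 6,8-dibromo-4H-chromen-4-one | O=C1C=COc2c(Br)cc(Br)cc12 | intermediate
5 | nitromethane | C[N+](=O)[O-] | starting material
6 | 6,8-dibromo-2-(nitromethyl)chroman-4-one, racemic | O=C1CC(C[N+](=O)[O-])Oc2c(Br)cc(Br)cc12 | intermediate
7 | (Z)-1-(3,5-dibromo-2-hydroxyphenyl)-4-nitrobut-2-en-1-one | O=C(/C=C\C[N+](=O)[O-])c1cc(Br)cc(Br)c1O | intermediate
8 | (Z)-4-amino-1-(3,5-dibromo-2-hydroxyphenyl)but-2-en-1-one | NC/C=C\C(=O)c1cc(Br)cc(Br)c1O | intermediate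
9 | 2,4-dibromo-6-(2H-pyrrol-5-yl)phenol | Oc1c(Br)cc(Br)cc1C1=NCC=C1 | intermediate
10 | 2,4-dibromo-6-(1H-pyrrol-2-yl)phenol | Oc1c(Br)cc(Br)cc1-c1ccc[nH]1 | intermediate
11 | pentabromopseudilin, 2,4-dibromo-6-(3,4,5-tribromo-1H-pyrrol-2-yl)phenol | Oc1c(Br)cc(Br)cc1-c1[nH]c(Br)c(Br)c1Br | target

**Step count**
Total: 4 steps. Longest linear sequence: 4 steps (1 to 11).

**Steps most likely to fail**

Step 3 (proposed new method). Several processes may go wrong:
- The nitronate may add too slowly to a chromone without an activating group at C3, so that base-mediated cleavage of the pyranone ring takes over.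
- Zinc may saturate the enone before the amine condenses, which ends at the pyrroline oxidation level.
- The free amine may oligomerize by intermolecular aza-Michael addition while the enone still has the wrong geometry.
- Excess nitromethane is reduced as well and consumes zinc, which is why zinc is used in large excess.

The fallback sets out from 1, comes back to the route at 10 and uses only known reaction types. The lithium dianion of 1 (LiN(SiMe3)2, 2.2 equiv, THF, −78 °C) should be C-allylated with allyl bromide to 1-(3,5-dibromo-2-hydroxyphenyl)pent-4-en-1-one F1. Ozonolysis of the terminal alkene (O3, CH2Cl2/MeOH, −78 °C, then Me2S) should give 4-(3,5-dibromo-2-hydroxyphenyl)-4-oxobutanal F2. Paal–Knorr condensation of this 1,4-dicarbonyl compound with NH4OAc in AcOH at 60 °C should then close the pyrrole to 10.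

Step 4. Over-oxidation of the electron-rich hydroxyphenylpyrrole by the brominating agent, ipso attack, or incomplete bromination that leaves mixtures of di- and tribromides may occur. The fallback sets out from 10 and comes back at 11. The phenol is masked first with Ac2O and pyridine in CH2Cl2 at 0 °C to give 2,4-dibromo-6-(1H-pyrrol-2-yl)phenyl acetate F3, which lowers the oxidation sensitivity of the aryl ring. Bromination with NBS (3 equiv, THF, −78 to 0 °C) should give 2,4-dibromo-6-(3,4,5-tribromo-1H-pyrrol-2-yl)phenyl acetate F4. Methanolysis of the aryl acetate (K2CO3, MeOH, rt, then dilute acid) should release 11.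

Step 1. O-methylation of the acidic dibromophenol by the amide acetal, or incomplete condensation, may erode the supply of the chromone. The fallback sets out from 1 and comes back at 4 by the formylation route. Claisen condensation of 1 with ethyl formate (NaH, THF, 0 °C to rt) should give the β-ketoaldehyde in its cyclic hemiacetal form, racemic 6,8-dibromo-2-hydroxychroman-4-one F5. Acid dehydration (conc. HCl, AcOH, 60 °C) should then give 4.

**Further compounds**
F1 | step 3 | 1-(3,5-dibromo-2-hydroxyphenyl)pent-4-en-1-one | C=CCCC(=O)c1cc(Br)cc(Br)c1O
F2 | step 3 | 4-(3,5-dibromo-2-hydroxyphenyl)-4-oxobutanal | O=CCCC(=O)c1cc(Br)cc(Br)c1O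
F3 | step 4 | 2,4-dibromo-6-(1H-pyrrol-2-yl)phenyl acetate | CC(=O)Oc1c(Br)cc(Br)cc1-c1ccc[nH]1
F4 | step 4 | 2,4-dibromo-6-(3,4,5-tribromo-1H-pyrrol-2-yl)phenyl acetate | CC(=O)Oc1c(Br)cc(Br)cc1-c1[nH]c(Br)c(Br)c1Br
F5 | step 1 | 6,8-dibromo-2-hydroxychroman-4-one, racemic | O=C1CC(O)Oc2c(Br)cc(Br)cc12
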